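**Assumption (one line):** The stereocentre in the target SMILES is (R) by CIP analysis; the sense of induction of the proposed Ni/NHC step cannot be predicted, so the ligand antipode that gives the (R)-carbinol is used.

## Retrosynthetic overview

1. Target ⇐ global deprotection (three MOM ethers, one TES ether) of a 5-hydroxy-7,3′,4′-tri-O-MOM isoflavone that already carries both side chains.
2. C8–prenyl bond ⇐ para-Claisen–Cope relay from a 5-O-prenyl ether, with C6 already blocked.
3. C2″–C3″ bond and the only stereocentre ⇐ proposed Ni(0)/chiral-NHC, branched-selective reductive coupling of the C6 arylacetaldehyde with propyne and Et3SiH.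
4. C6–C1″ bond ⇐ ortho-Claisen of the 5-O-allyl ether, then Lemieux–Johnson cleavage with the 5-OH masked as acetate.
5. Ring order: A ring (phloroglucinol) and B ring (3,4-dihydroxyphenylacetic acid) are bought and joined by Friedel–Crafts acylation; the pyranone C ring is closed last by C1 insertion to give orobol.

## Route

Step 1
Reactants: 1 phloroglucinol (benzene-1,3,5-triol); 2 3,4-dihydroxyphenylacetic acid
Product: 3 2-(3,4-dihydroxyphenyl)-1-(2,4,6-trihydroxyphenyl)ethan-1-one (deoxybenzoin)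
Conditions: BF3·OEt2 (neat), 85 °C, 2 h; aq. NaOAc work-up
Reagents that add atoms: none
Why: BF3-promoted Friedel–Crafts (Houben–Hoesch-type) C-acylation of the symmetric, very nucleophilic phloroglucinol by the free arylacetic acid gives the deoxybenzoin with no regiochemical issue and no stereocentre.

Step 2
Reactants: 3 deoxybenzoin
Product: 5 orobol (3-(3,4-dihydroxyphenyl)-5,7-dihydroxy-4H-chromen-4-one), via dimethylamino-enone 4 (not isolated)
Conditions: DMF, BF3·OEt2 (3 equiv), MsCl (3 equiv), 50 → 80 °C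
Reagents that add atoms: N,N-dimethylformamide, CN(C)C=O
Why: Vilsmeier-type C1 insertion (deoxybenzoin route to isoflavones) in which the DMF/MsCl iminium formylates the active methylene, an ortho-OH adds and Me2NH is lost to close the pyranone; the two ortho-OH groups are equivalent.

Step 3
Reactants: 5 orobol
Product: 6 3-[3,4-bis(methoxymethoxy)phenyl]-5-hydroxy-7-(methoxymethoxy)-4H-chromen-4-one
Conditions: MOMCl (3.3 equiv), i-Pr2NEt (4 equiv), DMF, 0 °C → rt
Reagents that add atoms: chloromethyl methyl ether (MOMCl), COCCl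
Why: Williamson-type MOM protection alkylates the three free phenols (7, 3′, 4′) while the 5-OH, hydrogen-bonded to C4=O, stays free.

Step 4
Reactants: 6 tri-O-MOM orobol; 7 allyl bromide (3-bromoprop-1-ene)
Product: 8 3-[3,4-bis(methoxymethoxy)phenyl]-7-(methoxymethoxy)-5-(prop-2-en-1-yloxy)-4H-chromen-4-one
Conditions: 7 (1.5 equiv), K2CO3, DMF, 60 °C
Reagents that add atoms: none
Why: Williamson O-allylation of the remaining chelated 5-OH under more forcing carbonate/DMF conditions.

Step 5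
Reactants: 8 5-O-allyl ether
Product: 10 3-[3,4-bis(methoxymethoxy)phenyl]-5-hydroxy-7-(methoxymethoxy)-6-(prop-2-en-1-yl)-4H-chromen-4-one, via 6-allyl ortho-dienone 9 (not isolated)
Conditions: PhNEt2, 200 °C, sealed tube, 3 h
Reagents that add atoms: none
Why: Aromatic Claisen [3,3] rearrangement in which C6 is the only free ortho position of the 5-O-allyl ether (C4a is quaternary), so the allyl group goes to C6 and the dienone tautomerises to the phenol; no stereocentre is formed.

Step 6
Reactants: 10 6-allyl-5-hydroxy isoflavone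
Product: 11 3-[3,4-bis(methoxymethoxy)phenyl]-7-(methoxymethoxy)-4-oxo-6-(prop-2-en-1-yl)-4H-chromen-5-yl acetate
Conditions: Ac2O, pyridine, DMAP (cat.), CH2Cl2, rt
Reagents that add atoms: acetic anhydride, CC(=O)OC(C)=O
Why: O-Acetylation masks the 5-OH so that the arylacetaldehyde made next cannot close to a lactol or benzofuran and no acidic O–H is present in the Ni step; the acetate is orthogonal to MOM and silyl groups.

Step 7
Reactants: 11 5-acetate
Product: 13 3-[3,4-bis(methoxymethoxy)phenyl]-7-(methoxymethoxy)-4-oxo-6-(2-oxoethyl)-4H-chromen-5-yl acetate, via 2,3-diol 12 (not isolated)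
Conditions: OsO4 (2 mol %), NaIO4 (4 equiv), 2,6-lutidine, dioxane–H2O (3:1), rt
Reagents that add atoms: osmium tetroxide, O=[Os](=O)(=O)=O; sodium periodate, [Na+].[O-]I(=O)(=O)=O; water, O
Why: Lemieux–Johnson oxidation in which catalytic OsO4 dihydroxylates the only isolated alkene (the chromone C2=C3 is an electron-poor vinylogous ester) and periodate cleaves the diol to the arylacetaldehyde.

Step 8
Reactants: 13 arylacetaldehyde; 14 propyne
Product: 15 3-[3,4-bis(methoxymethoxy)phenyl]-7-(methoxymethoxy)-6-[(2R)-3-methyl-2-(triethylsilyloxy)but-3-en-1-yl]-4-oxo-4H-chromen-5-yl acetate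
Conditions: Ni(cod)2 (10 mol %), L*·HCl + KOt-Bu (10 mol % each, premixed), 14 (3 equiv), Et3SiH (2 equiv), THF, rt; L* = trans-4,5-diphenyl-1,3-bis[2,6-di(pentan-3-yl)phenyl]imidazolidin-2-ylidene, whose handedness is selected to give (R)-15
Reagents that add atoms: triethylsilane, CC[SiH](CC)CC
Why: Proposed new method: a Ni(0) complex of a very bulky, backbone-chiral NHC joins aldehyde and propyne by oxidative cyclisation to an oxanickelacyclopentene, the large N-aryl groups push the alkyne methyl away from nickel so the C–C bond forms at the internal alkyne carbon (isopropenyl product) while the chiral pocket selects one aldehyde face to set C2″ as (R), and σ-bond metathesis with Et3SiH followed by C–H reductive elimination releases the silyl ether; the closest known reaction type is the Ni(0)/NHC/silane aldehyde–alkyne reductive coupling, where ligand-controlled regio-reversal and enantiocontrol are known for internal and aryl alkynes but not for propyne giving enantioenriched isopropenyl carbinols.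

Step 9
Reactants: 15 (R)-TES ether acetate
Product: 16 3-[3,4-bis(methoxymethoxy)phenyl]-5-hydroxy-7-(methoxymethoxy)-6-[(2R)-3-methyl-2-(triethylsilyloxy)but-3-en-1-yl]-4H-chromen-4-one
Conditions: K2CO3 (0.5 equiv), MeOH–THF (2:1), 0 °C, 30 min
Reagents that add atoms: none
Why: Zemplén-type transesterification removes the aryl acetate selectively, since the secondary TES ether, the MOM ethers and the chromone tolerate brief K2CO3/MeOH at 0 °C; the stereocentre is untouched.

Step 10
Reactants: 16 5-hydroxy TES ether; 17 prenyl bromide (1-bromo-3-methylbut-2-ene)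
Product: 18 3-[3,4-bis(methoxymethoxy)phenyl]-7-(methoxymethoxy)-5-[(3-methylbut-2-en-1-yl)oxy]-6-[(2R)-3-methyl-2-(triethylsilyloxy)but-3-en-1-yl]-4H-chromen-4-one
Conditions: 17 (3 equiv), Cs2CO3, DMF, 45 °C
Reagents that add atoms: none
Why: Williamson O-prenylation (SN2 on a primary allylic bromide) of the hindered, chelated 5-OH as its more reactive caesium phenoxide.

Step 11
Reactants: 18 5-O-prenyl ether
Product: 21 3-[3,4-bis(methoxymethoxy)phenyl]-5-hydroxy-7-(methoxymethoxy)-8-(3-methylbut-2-en-1-yl)-6-[(2R)-3-methyl-2-(triethylsilyloxy)but-3-en-1-yl]-4H-chromen-4-one, via C6 ortho-dienone 19 (not isolated), via C8 para-dienone 20 (not isolated)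
Conditions: PhNEt2 (degassed), 190 °C, sealed tube
Reagents that add atoms: none
Why: para-Claisen (Claisen–Cope) rearrangement in which the [3,3] shift from O5 to the substituted C6 gives a blocked dienone that cannot enolise, the 1,1-dimethylallyl unit (the only allylic group on C6) is relayed by a Cope [3,3] shift to C8 as a normal prenyl group, and the C8–H dienone tautomerises; the stereocentre is a spectator.

Step 12
Reactants: 21 fully substituted protected isoflavone
Product: 22 3-(3,4-dihydroxyphenyl)-5,7-dihydroxy-6-[(2R)-2-hydroxy-3-methylbut-3-en-1-yl]-8-(3-methylbut-2-en-1-yl)-4H-chromen-4-one (CNP0305771.1)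
Conditions: 3 M aq. HCl–MeOH (1:5), 45 °C, under Ar
Reagents that add atoms: none
Why: Acid-catalysed solvolysis (global deprotection) cleaves the three MOM acetals and the TES ether at a temperature below that needed for chroman formation or allylic ionisation, and no bond to the stereocentre is broken, so (R) is retained.

## Compound list

1 | phloroglucinol (benzene-1,3,5-triol) | Oc1cc(O)cc(O)c1 | starting material
2 | 3,4-dihydroxyphenylacetic acid | OC(=O)Cc1ccc(O)c(O)c1 | starting material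
3 | 2-(3,4-dihydroxyphenyl)-1-(2,4,6-trihydroxyphenyl)ethan-1-one (deoxybenzoin) | O=C(Cc1ccc(O)c(O)c1)c1c(O)cc(O)cc1O | intermediate
4 | 2-(3,4-dihydroxyphenyl)-3-(dimethylamino)-1-(2,4,6-trihydroxyphenyl)prop-2-en-1-one (enaminone; not isolated; C=C geometry not defined) | CN(C)C=C(C(=O)c1c(O)cc(O)cc1O)c1ccc(O)c(O)c1 | intermediate
5 | orobol, 3-(3,4-dihydroxyphenyl)-5,7-dihydroxy-4H-chromen-4-one | Oc1cc2occ(-c3ccc(O)c(O)c3)c(=O)c2c(O)c1 | intermediate
6 | 3-[3,4-bis(methoxymethoxy)phenyl]-5-hydroxy-7-(methoxymethoxy)-4H-chromen-4-one | COCOc1cc2occ(-c3ccc(OCOC)c(OCOC)c3)c(=O)c2c(O)c1 | intermediate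
7 | allyl bromide (3-bromoprop-1-ene) | C=CCBr | starting material
8 | 3-[3,4-bis(methoxymethoxy)phenyl]-7-(methoxymethoxy)-5-(prop-2-en-1-yloxy)-4H-chromen-4-one | COCOc1cc2occ(-c3ccc(OCOC)c(OCOC)c3)c(=O)c2c(OCC=C)c1 | intermediate
9 | 3-[3,4-bis(methoxymethoxy)phenyl]-7-(methoxymethoxy)-6-(prop-2-en-1-yl)-6H-chromene-4,5-dione (ortho-dienone; not isolated; C6 racemic) | C=CCC1C(=O)C2=C(OC=C(c3ccc(OCOC)c(OCOC)c3)C2=O)C=C1OCOC | intermediate
10 | 3-[3,4-bis(methoxymethoxy)phenyl]-5-hydroxy-7-(methoxymethoxy)-6-(prop-2-en-1-yl)-4H-chromen-4-one | C=CCc1c(OCOC)cc2occ(-c3ccc(OCOC)c(OCOC)c3)c(=O)c2c1O | intermediate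
11 | 3-[3,4-bis(methoxymethoxy)phenyl]-7-(methoxymethoxy)-4-oxo-6-(prop-2-en-1-yl)-4H-chromen-5-yl acetate | C=CCc1c(OCOC)cc2occ(-c3ccc(OCOC)c(OCOC)c3)c(=O)c2c1OC(C)=O | intermediate
12 | 3-[3,4-bis(methoxymethoxy)phenyl]-6-(2,3-dihydroxypropyl)-7-(methoxymethoxy)-4-oxo-4H-chromen-5-yl acetate (diol; not isolated; carbinol centre racemic) | OCC(O)Cc1c(OCOC)cc2occ(-c3ccc(OCOC)c(OCOC)c3)c(=O)c2c1OC(C)=O | intermediate
13 | 3-[3,4-bis(methoxymethoxy)phenyl]-7-(methoxymethoxy)-4-oxo-6-(2-oxoethyl)-4H-chromen-5-yl acetate | O=CCc1c(OCOC)cc2occ(-c3ccc(OCOC)c(OCOC)c3)c(=O)c2c1OC(C)=O | intermediate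
14 | propyne | CC#C | starting material
15 | 3-[3,4-bis(methoxymethoxy)phenyl]-7-(methoxymethoxy)-6-[(2R)-3-methyl-2-(triethylsilyloxy)but-3-en-1-yl]-4-oxo-4H-chromen-5-yl acetate | C=C(C)[C@H](O[Si](CC)(CC)CC)Cc1c(OCOC)cc2occ(-c3ccc(OCOC)c(OCOC)c3)c(=O)c2c1OC(C)=O | intermediate
16 | 3-[3,4-bis(methoxymethoxy)phenyl]-5-hydroxy-7-(methoxymethoxy)-6-[(2R)-3-methyl-2-(triethylsilyloxy)but-3-en-1-yl]-4H-chromen-4-one | C=C(C)[C@H](O[Si](CC)(CC)CC)Cc1c(OCOC)cc2occ(-c3ccc(OCOC)c(OCOC)c3)c(=O)c2c1O | intermediate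
17 | prenyl bromide (1-bromo-3-methylbut-2-ene) | CC(C)=CCBr | starting material
18 | 3-[3,4-bis(methoxymethoxy)phenyl]-7-(methoxymethoxy)-5-[(3-methylbut-2-en-1-yl)oxy]-6-[(2R)-3-methyl-2-(triethylsilyloxy)but-3-en-1-yl]-4H-chromen-4-one | C=C(C)[C@H](O[Si](CC)(CC)CC)Cc1c(OCOC)cc2occ(-c3ccc(OCOC)c(OCOC)c3)c(=O)c2c1OCC=C(C)C | intermediate
19 | 3-[3,4-bis(methoxymethoxy)phenyl]-7-(methoxymethoxy)-6-(2-methylbut-3-en-2-yl)-6-[(2R)-3-methyl-2-(triethylsilyloxy)but-3-en-1-yl]-6H-chromene-4,5-dione (ortho-dienone; not isolated; C6 epimers) | C=C(C)[C@H](O[Si](CC)(CC)CC)CC1(C(C)(C)C=C)C(=O)C2=C(OC=C(c3ccc(OCOC)c(OCOC)c3)C2=O)C=C1OCOC | intermediate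
20 | 3-[3,4-bis(methoxymethoxy)phenyl]-7-(methoxymethoxy)-8-(3-methylbut-2-en-1-yl)-6-[(2R)-3-methyl-2-(triethylsilyloxy)but-3-en-1-yl]-8H-chromene-4,5-dione (para-dienone; not isolated; C8 epimers) | C=C(C)[C@H](O[Si](CC)(CC)CC)CC1=C(OCOC)C(CC=C(C)C)C2=C(C1=O)C(=O)C(c3ccc(OCOC)c(OCOC)c3)=CO2 | intermediate
21 | 3-[3,4-bis(methoxymethoxy)phenyl]-5-hydroxy-7-(methoxymethoxy)-8-(3-methylbut-2-en-1-yl)-6-[(2R)-3-methyl-2-(triethylsilyloxy)but-3-en-1-yl]-4H-chromen-4-one | C=C(C)[C@H](O[Si](CC)(CC)CC)Cc1c(OCOC)c(CC=C(C)C)c2occ(-c3ccc(OCOC)c(OCOC)c3)c(=O)c2c1O | intermediate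
22 | 3-(3,4-dihydroxyphenyl)-5,7-dihydroxy-6-[(2R)-2-hydroxy-3-methylbut-3-en-1-yl]-8-(3-methylbut-2-en-1-yl)-4H-chromen-4-one (CNP0305771.1) | C=C(C)[C@H](O)Cc1c(O)c(CC=C(C)C)c2occ(-c3ccc(O)c(O)c3)c(=O)c2c1O | target

## Step count and risk

Total step count: 12. Longest linear sequence: 12 steps (1 + 2 → 22); there is no side branch.

Three steps most likely to fail:

**Step 8 (proposed new Ni/NHC coupling).** Possible failures are the linear (E)-propenyl regioisomer, low ee, Ni–H reduction of the chromone C2=C3, or propyne oligomerisation. The fallback uses known chemistry and sets out from 13. A catalytic asymmetric Nozaki–Hiyama–Kishi coupling with 2-iodopropene (CrCl2 with a chiral oxazoline–sulfonamide ligand, NiCl2 co-catalyst, Mn, Cp2ZrCl2, MeCN, rt) tolerates the acetate and the chromone and gives 3-[3,4-bis(methoxymethoxy)phenyl]-6-[(2R)-2-hydroxy-3-methylbut-3-en-1-yl]-7-(methoxymethoxy)-4-oxo-4H-chromen-5-yl acetate F1. Silylation (Et3SiCl, imidazole, DMF, 0 °C) then comes back to the route at 15.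

**Step 11 (para-Claisen–Cope on a congested ring).** The ipso attack at the substituted C6 may be slow, and loss of isoprene or abnormal products can compete; the hindered O-alkylation of step 10 is a related weak point. The fallback sets out from 16 and bypasses both steps. Electrophilic iodination at C8, the only free A-ring position (NIS, DMF, 0 °C), gives 3-[3,4-bis(methoxymethoxy)phenyl]-5-hydroxy-8-iodo-7-(methoxymethoxy)-6-[(2R)-3-methyl-2-(triethylsilyloxy)but-3-en-1-yl]-4H-chromen-4-one F2. Stille coupling with tributyl(3-methylbut-2-en-1-yl)stannane (Pd(PPh3)4, DMF, 80 °C) then comes back to the route at 21.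

**Step 12 (acidic global deprotection).** Protic acid may cyclise a phenol onto the prenyl or isopropenyl group (chroman formation) or ionise the allylic carbinol. The fallback sets out from 21 and avoids Brønsted acid. Silyl-triflate transacetalisation (TMSOTf, 2,2′-bipyridyl, MeCN, 0 °C → rt) exchanges the three aryl MOM groups for silyl groups and gives 5-hydroxy-8-(3-methylbut-2-en-1-yl)-6-[(2R)-3-methyl-2-(triethylsilyloxy)but-3-en-1-yl]-7-(trimethylsilyloxy)-3-[3,4-bis(trimethylsilyloxy)phenyl]-4H-chromen-4-one F3. Buffered fluoride (HF·pyridine, pyridine, THF, 0 °C) then removes all silyl groups and arrives at 22.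

## Further compounds

F1 | step 8 | 3-[3,4-bis(methoxymethoxy)phenyl]-6-[(2R)-2-hydroxy-3-methylbut-3-en-1-yl]-7-(methoxymethoxy)-4-oxo-4H-chromen-5-yl acetate | C=C(C)[C@H](O)Cc1c(OCOC)cc2occ(-c3ccc(OCOC)c(OCOC)c3)c(=O)c2c1OC(C)=O
F2 | step 11 | 3-[3,4-bis(methoxymethoxy)phenyl]-5-hydroxy-8-iodo-7-(methoxymethoxy)-6-[(2R)-3-methyl-2-(triethylsilyloxy)but-3-en-1-yl]-4H-chromen-4-one | C=C(C)[C@H](O[Si](CC)(CC)CC)Cc1c(OCOC)c(I)c2occ(-c3ccc(OCOC)c(OCOC)c3)c(=O)c2c1O
F3 | step 12 | 5-hydroxy-8-(3-methylbut-2-en-1-yl)-6-[(2R)-3-methyl-2-(triethylsilyloxy)but-3-en-1-yl]-7-(trimethylsilyloxy)-3-[3,4-bis(trimethylsilyloxy)phenyl]-4H-chromen-4-one | C=C(C)[C@H](O[Si](CC)(CC)CC)Cc1c(O[Si](C)(C)C)c(CC=C(C)C)c2occ(-c3ccc(O[Si](C)(C)C)c(O[Si](C)(C)C)c3)c(=O)c2c1O
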